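**Retrosynthetic overview**

1. The pyranone ring of the chroman-4-one is cut at C2–C3 and at C4–C4a. This is a formal [4+2] annulation of an O-aryl oxocarbenium ion (O1–C2, from 1-(chloromethoxy)-3,5-dimethoxybenzene) with the C3=C4=O unit of a benzocyclobutenylidene ketene.
2. Enabling feature: C2 is a methylene at the formaldehyde level between O1 and C3, C3 is the nucleophilic α-carbon of a ketene, and C4a is an ortho carbon of a symmetric 3,5-dimethoxyphenyl ether activated by the C5 and C7 methoxy groups, so the acyl carbon C4 can close on it once C2–C3 exists.
3. The ketene is made in the same flask by Wolff ring contraction of 2-diazo-6,7-dimethoxyindan-1-one, which builds the four-membered ring. A chiral chloride-binding squaramide sets the spiro centre C3.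
4. Ring order: both benzene rings are bought, then the cyclobutene (ring contraction), then the pyranone ring (annulation). Four steps in all.

Key step: step 4

Remark: 6,7-dimethoxyindan-1-one (1) is taken as a catalogue compound.
Remark: "the squaramide" in step 4 is 3-{[3,5-bis(trifluoromethyl)phenyl]amino}-4-({(2S)-3,3-dimethyl-1-oxo-1-[(2R)-2-(phenanthren-9-yl)pyrrolidin-1-yl]butan-2-yl}amino)cyclobut-3-ene-1,2-dione or its enantiomer, a chiral dual hydrogen-bond donor without nucleophilic sulfur.

**Step 1**
Reactants: 1 6,7-dimethoxyindan-1-one
Product: 3 2-diazo-6,7-dimethoxyindan-1-one, via 2-trifluoroacetyl ketone 2 (not isolated)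
Conditions: LiN(SiMe3)2, THF, −78 °C; CF3CO2CH2CF3; then 4-acetamidobenzenesulfonyl azide, Et3N, H2O, MeCN, rt
Reagents that add atoms: 4-acetamidobenzenesulfonyl azide, CC(=O)Nc1ccc(cc1)S(=O)(=O)N=[N+]=[N-]; 2,2,2-trifluoroethyl trifluoroacetate, O=C(OCC(F)(F)F)C(F)(F)F (its CF3CO group is present in 2 only and is lost again)
Why: C-Trifluoroacetylation of the kinetic lithium enolate gives the activated 1,3-dicarbonyl 2, which undergoes deacylative Regitz diazo transfer with the sulfonyl azide, the standard route from aryl ketones to α-diazo ketones.

**Step 2**
Reactants: 4 3,5-dimethoxyphenol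
Product: 5 1,3-dimethoxy-5-[(methylsulfanyl)methoxy]benzene
Conditions: NaH, NaI (cat.), DMF, 0 °C → rt
Reagents that add atoms: chloromethyl methyl sulfide, CSCCl
Why: Williamson O-alkylation of the sodium phenoxide by the α-chloro sulfide gives the methylthiomethyl ether, and the hard phenoxide oxygen in DMF should react in preference to the ring carbons.

**Step 3**
Reactants: 5 1,3-dimethoxy-5-[(methylsulfanyl)methoxy]benzene
Product: 6 1-(chloromethoxy)-3,5-dimethoxybenzene
Conditions: SO2Cl2 (1.0 equiv), CH2Cl2, −78 → 0 °C; volatiles removed in vacuo; used at once
Reagents that add atoms: sulfuryl chloride, O=S(=O)(Cl)Cl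
Why: S-Chlorination of the O,S-acetal and fragmentation of the chlorosulfonium ion to MeSCl and the oxocarbenium chloride is the standard conversion of methylthiomethyl aryl ethers into aryl chloromethyl ethers, and the sulfide sulfur should be chlorinated much faster than the arene at low temperature.

**Step 4**
Reactants: 3 2-diazo-6,7-dimethoxyindan-1-one, 6 1-(chloromethoxy)-3,5-dimethoxybenzene
Product: 9 (S)-4,5,5′,7′-tetramethoxyspiro[bicyclo[4.2.0]octa-1,3,5-triene-7,3′-chroman]-4′-one (target), via benzocyclobutenylidene ketene 7 (not isolated), via (S)-acid chloride 8 (not isolated)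
Conditions: 3 (1.2 equiv), hν (390–405 nm LED), t-BuOMe, −40 °C, until 3 is consumed; then 6 (1.0 equiv), the squaramide (10 mol %), −78 → −40 °C, dark; then (CF3)2CHOH, −40 °C → rt
Reagents that add atoms: none
Why: Proposed new method: Wolff rearrangement of 3 (1,2-shift of the aryl carbon from the carbonyl carbon to the carbene carbon, a ring contraction that closes the cyclobutene) gives the flat aryl alkyl ketene 7; the squaramide binds the chloride of 6 and exposes the O-aryl oxocarbenium ion pair, the nucleophilic ketene α-carbon (later C3) attacks its CH2 carbon (later C2), and the bound chloride collapses on the acylium carbon (later C4) to give 8, a net catalytic insertion of the ketene C=C into the C–Cl bond that regenerates the catalyst without any by-product. The closest known reaction types are the ZnCl2-catalysed addition of α-chloro ethers across ketenes to β-alkoxy acyl chlorides, enantioselective substitutions of α-chloro ethers under anion-binding catalysis by chiral hydrogen-bond donors, and the oxa-Povarov annulation of O-aryl oxocarbenium ions with alkenes, of which the whole step is the ketene version and a formal [4+2] annulation. In (CF3)2CHOH the acid chloride then ionizes and closes the pyranone ring by a 6-exo-trig Friedel–Crafts acylation at C4a (C4–C4a bond), as known for the cyclization of electron-rich aryl-tethered acid chlorides in this solvent without a Lewis acid. The only stereocentre, C3, is set in the C2–C3 bond formation by the catalyst: the ketene must lie face-on over the catalyst-bound ion pair so that the chloride can pass from C2 to C4, and the pyrrolidine aryl group then tells the dimethoxybenzo edge from the CH2 edge of the planar cyclobutene; the sense of induction is to be fixed by experiment with both catalyst antipodes, and the quaternary centre cannot epimerize in the acidic last stage. Regioselectivity needs no control, because the two positions ortho to the OCH2 group of 6 are equivalent and each is ortho to one methoxy group and para to the other, while the position between the methoxy groups cannot reach the acyl carbon. The chemoselectivity that is needed (attack of the ketene on the ion pair before arene self-alkylation of 6, ketene dimerization or alkylation of unreacted diazo ketone) is secured by completing the photolysis first, by low temperature and by the absence of a free Lewis acid.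

**Compound list**

1 | 6,7-dimethoxyindan-1-one | O=C1CCc2ccc(OC)c(OC)c21 | starting material
2 | 6,7-dimethoxy-2-(trifluoroacetyl)indan-1-one (racemic, enolized; formed as its lithium enolate) | O=C1C(C(=O)C(F)(F)F)Cc2ccc(OC)c(OC)c21 | intermediate
3 | 2-diazo-6,7-dimethoxyindan-1-one | [N-]=[N+]=C1Cc2ccc(OC)c(OC)c2C1=O | intermediate
4 | 3,5-dimethoxyphenol | COc1cc(O)cc(OC)c1 | starting material
5 | 1,3-dimethoxy-5-[(methylsulfanyl)methoxy]benzene | COc1cc(OCSC)cc(OC)c1 | intermediate
6 | 1-(chloromethoxy)-3,5-dimethoxybenzene | COc1cc(OCCl)cc(OC)c1 | intermediate
7 | (4,5-dimethoxybicyclo[4.2.0]octa-1,3,5-trien-7-ylidene)methanone (benzocyclobutenylidene ketene) | O=C=C1Cc2ccc(OC)c(OC)c21 | intermediate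
8 | (S)-7-[(3,5-dimethoxyphenoxy)methyl]-4,5-dimethoxybicyclo[4.2.0]octa-1,3,5-triene-7-carbonyl chloride | COc1cc(OC[C@@]2(Cc3ccc(OC)c(OC)c32)C(Cl)=O)cc(OC)c1 | intermediate
9 | (S)-4,5,5′,7′-tetramethoxyspiro[bicyclo[4.2.0]octa-1,3,5-triene-7,3′-chroman]-4′-one (CNP0192565.1) | COc1cc(OC)c2c(c1)OC[C@@]1(Cc3ccc(OC)c(OC)c31)C2=O | target

**Totals**

Total step count: 4. Longest linear sequence: 3 steps (4 → 5 → 6 → 9).

**Steps most likely to fail**

1. Step 4 (proposed new method). The enantiofacial discrimination in the ion-pair C–C bond formation may be poor. Chloride abstraction may also be too slow, so that ketene dimerization, N-acylation of the catalyst by the ketene, or decarbonylation of the tertiary acylium in the last stage take over. The fallback uses known chemistry, sets out from 3 (and uses 6) and comes back to the route at 8: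
   - Photolysis of 3 in methanol (Wolff rearrangement with trapping) should give the racemic methyl ester F1.
   - Deprotonation with LiN(i-Pr)2 in THF at −78 °C and alkylation of the ester enolate with 6 should give the racemic quaternary ester F2.
   - KOH in aqueous methanol should give the racemic acid F3.
   - Classical resolution by crystallization of its salt with one enantiomer of 1-phenylethylamine should give the (S)-acid F4.
   - (COCl)2 with catalytic DMF in CH2Cl2 converts F4 into 8, which is cyclized in (CF3)2CHOH as in step 4 to 9.

2. Step 3. The electron-rich ring may be chlorinated by SO2Cl2 or sulfenylated by the MeSCl that is set free, and the chloromethyl ether may hydrolyse or self-alkylate on handling. The fallback sets out from 5 and comes back at 6: S-methylation with MeOTf in CH2Cl2 at −40 °C should give the sulfonium triflate F5, and n-Bu4NCl then displaces dimethyl sulfide to give 6, with no electrophilic chlorine or sulfenyl chloride present.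

3. Step 1. Self-aldol condensation of the indanone enolate may compete with C-trifluoroacetylation, and the acyl transfer may stay incomplete. The fallback sets out from 1 and comes back at 3: acid-mediated α-nitrosation (isoamyl nitrite, HCl, MeOH) should give the 2-oximino ketone F6, and the Forster reaction (NH2Cl from aqueous NH3 and NaOCl, 0 °C) converts it into 3 without an enolate.

**Further compounds**

F1 | step 4 | methyl 4,5-dimethoxybicyclo[4.2.0]octa-1,3,5-triene-7-carboxylate (racemic) | COC(=O)C1Cc2ccc(OC)c(OC)c21
F2 | step 4 | methyl 7-[(3,5-dimethoxyphenoxy)methyl]-4,5-dimethoxybicyclo[4.2.0]octa-1,3,5-triene-7-carboxylate (racemic) | COC(=O)C1(COc2cc(OC)cc(OC)c2)Cc2ccc(OC)c(OC)c21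
F3 | step 4 | 7-[(3,5-dimethoxyphenoxy)methyl]-4,5-dimethoxybicyclo[4.2.0]octa-1,3,5-triene-7-carboxylic acid (racemic) | OC(=O)C1(COc2cc(OC)cc(OC)c2)Cc2ccc(OC)c(OC)c21
F4 | step 4 | (S)-7-[(3,5-dimethoxyphenoxy)methyl]-4,5-dimethoxybicyclo[4.2.0]octa-1,3,5-triene-7-carboxylic acid | COc1cc(OC[C@@]2(Cc3ccc(OC)c(OC)c32)C(O)=O)cc(OC)c1
F5 | step 3 | [(3,5-dimethoxyphenoxy)methyl]dimethylsulfonium trifluoromethanesulfonate | COc1cc(OC[S+](C)C)cc(OC)c1.[O-]S(=O)(=O)C(F)(F)F
F6 | step 1 | 2-(hydroxyimino)-6,7-dimethoxyindan-1-one | O=C1C(=NO)Cc2ccc(OC)c(OC)c21
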